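**Retrosynthetic overview**
1. The two carboxyls are the ends of a cleaved ring A: the diacid comes from C2–C3 scission of a ring-A α-ketol in a tricyclic 8α,13-epoxylabd-14-en-2-one (late oxidative opening of ring A, as presumed in nature).
2. Rings B and C of that tricycle are closed in one cationic cascade from a monocyclic ring-A enone: the (E)-Δ8 olefin attacks C10 (enone β-carbon) to form ring B, and the C8 cation is trapped by the C13 tertiary hydroxyl to form the pyran ring C. This sets C10, C9 and C8 from C5.
3. In the target the CMe2CO2H and CH2CO2H arms are cis on ring B (A/B-cis, 5β series). A chair–chair closure of an all-E polyene cannot give this, so ring A is bought in, used as the template that enforces the cis junction, and cut last.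
4. The enone comes from Stork–Danheiser alkylation and transposition of dimedone ethyl enol ether with a C11 iodide made from (R)-linalool, which supplies C13 and the E-olefin.
5. Ring order: A (preformed) → B and C together → A opened.

Assumption: the SMILES is taken literally. Labdane numbering (C1–C20) is used for ring positions.

**Step 1**
Reactants: 1 (R)-(−)-linalool
Product: 2 (2E,6R)-2,6-dimethylocta-2,7-diene-1,6-diol
Conditions: SeO2 (cat.), t-BuOOH, salicylic acid (cat.), CH2Cl2, rt
Reagents that add atoms: tert-butyl hydroperoxide CC(C)(C)OO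
Why: SeO2/t-BuOOH allylic oxidation (ene reaction then [2,3]-shift) attacks only the (E)-methyl of the trisubstituted olefin, which fixes the E geometry later needed at C8=C9, and the carbinol centre (later C13) is untouched.

**Step 2**
Reactants: 2 (2E,6R)-2,6-dimethylocta-2,7-diene-1,6-diol
Product: 4 (3R,6E)-8-chloro-3,7-dimethylocta-1,6-dien-3-ol, via allylic mesylate 3 (not isolated)
Conditions: MsCl, LiCl, 2,4,6-collidine, DMF, 0 °C
Reagents that add atoms: lithium chloride [Li+].[Cl-]
Why: Collington–Meyers chlorination, in which only the primary allylic hydroxyl is mesylated and then displaced by chloride (SN2) without allylic shift, the tertiary alcohol being inert.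

**Step 3**
Reactants: 4 (3R,6E)-8-chloro-3,7-dimethylocta-1,6-dien-3-ol
Product: 5 (3R,6E)-3,7-dimethyl-9-(phenylsulfanyl)nona-1,6-dien-3-ol
Conditions: PhSCH3, n-BuLi, DABCO, THF, 0 °C; then 4, −78 °C to rt (2.2 equiv of the lithium reagent)
Reagents that add atoms: (phenylsulfanyl)methyllithium [Li]CSc1ccccc1
Why: Corey–Jautelat one-carbon homologation, an SN2 displacement of the primary allylic chloride that installs C6 (the first equivalent of reagent only deprotonates the hydroxyl).

**Step 4**
Reactants: 5 (3R,6E)-3,7-dimethyl-9-(phenylsulfanyl)nona-1,6-dien-3-ol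
Product: 7 (3R,6E)-9-iodo-3,7-dimethylnona-1,6-dien-3-ol, via S-methylsulfonium iodide 6 (not isolated)
Conditions: CH3I (excess), NaI, CaCO3, DMF, 70 °C
Reagents that add atoms: iodomethane CI; sodium iodide [Na+].[I-]
Why: S-methylation gives the sulfonium salt and iodide then attacks its primary carbon (SN2) with loss of thioanisole, so no stereocentre or olefin is involved.

**Step 5**
Reactants: 8 3-ethoxy-5,5-dimethylcyclohex-2-en-1-one; 7 (3R,6E)-9-iodo-3,7-dimethylnona-1,6-dien-3-ol
Product: 10 3-ethoxy-6-[(3E,7R)-7-hydroxy-3,7-dimethylnona-3,8-dien-1-yl]-5,5-dimethylcyclohex-2-en-1-one (both C6 epimers), via lithium enolate 9 (not isolated)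
Conditions: 8 (2.2 equiv), LiN(i-Pr)2 (2.3 equiv), THF, −78 °C; then 7, DMPU, −78 to 0 °C
Reagents that add atoms: none
Why: Stork–Danheiser kinetic α′-alkylation of the vinylogous ester enolate by the primary iodide (one enolate equivalent serves as base for the hydroxyl); the new ring stereocentre (later C5) forms without control because the enolate is achiral and C13 is remote, so 10 is a 1:1 pair of epimers that is carried on and parted in step 8.

**Step 6**
Reactants: 10 3-ethoxy-6-[(3E,7R)-7-hydroxy-3,7-dimethylnona-3,8-dien-1-yl]-5,5-dimethylcyclohex-2-en-1-one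
Product: 12 4-[(3E,7R)-7-hydroxy-3,7-dimethylnona-3,8-dien-1-yl]-3,5,5-trimethylcyclohex-2-en-1-one (both C4 epimers), via tertiary carbinol 11 (not isolated)
Conditions: CH3Li (3 equiv), CeCl3, THF, −78 °C; then 1 M HCl, 0 °C, 20 min
Reagents that add atoms: methyllithium [Li]C; water O
Why: 1,2-addition of CH3Li (CeCl3 suppresses enolisation) followed by acid-induced hydrolysis and 1,3-carbonyl transposition (Stork–Danheiser enone synthesis) gives the 4-substituted isophorone, the ring stereocentre is not touched in the acidic stage, and the tertiary allylic alcohol survives brief cold dilute acid.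

**Step 7**
Reactants: 12 4-[(3E,7R)-7-hydroxy-3,7-dimethylnona-3,8-dien-1-yl]-3,5,5-trimethylcyclohex-2-en-1-one
Product: 14 6-hydroxy-4-[(3E,7R)-7-hydroxy-3,7-dimethylnona-3,8-dien-1-yl]-3,5,5-trimethylcyclohex-2-en-1-one (epimers at C4 and C6), via dipotassium enolate alkoxide 13 (not isolated)
Conditions: KN(SiMe3)2 (2.2 equiv), THF, −78 °C; then 2-(phenylsulfonyl)-3-phenyloxaziridine, −78 °C; H2O
Reagents that add atoms: 2-(phenylsulfonyl)-3-phenyloxaziridine O=S(=O)(c1ccccc1)N1OC1c1ccccc1
Why: kinetic deprotonation at the only α′ position (cross-conjugated enolate) and Davis enolate hydroxylation place the future C3 oxygen, and the new carbinol centre is of no consequence because C3 ends as a carboxyl carbon.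

**Step 8**
Reactants: 14 6-hydroxy-4-[(3E,7R)-7-hydroxy-3,7-dimethylnona-3,8-dien-1-yl]-3,5,5-trimethylcyclohex-2-en-1-one
Product: 15 (13R)-8α,13-epoxy-3ξ-hydroxy-5β-labd-14-en-2-one (A/B cis; 5β-H, 9α-H, 10β-CH3, 8β-CH3; C3 epimers)
Conditions: MeAlCl2 (3.5 equiv), CH2Cl2, −78 to −30 °C; aq. KNaC4H4O6; SiO2 chromatography
Reagents that add atoms: none
Why: Proposed new method: MeAlCl2 turns both hydroxyls into aluminium alkoxides and chelates the α-aluminoxy enone, so the (E)-8,9-olefin adds through C9 to the enone β-carbon C10 (axial attack from the side of the equatorial C5 tether gives the cis A/B junction, and a chair ring B with the E-olefin puts H9 anti and the C8 methyl syn to the C10 methyl), and the C8 cation is captured anti by the C13 alkoxide to give the trans-fused pyran with C13 untouched; the closest known reaction types are the Lewis-acid-induced alkene–enone (cation–olefin) cyclisation and the hydroxyl-terminated polyene cyclisation of nerolidol to caparrapi oxide; each ring epimer of 14 reacts under control of its own C5, so the two series emerge as diastereomers (as manoyl oxide and its 13-epimer do) and the unwanted one is removed by chromatography.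

**Step 9**
Reactants: 15 (13R)-8α,13-epoxy-3ξ-hydroxy-5β-labd-14-en-2-one
Product: 17 2-[(2R,4aR,5S,6S,8aR)-5-(carboxymethyl)-2-ethenyl-2,5,8a-trimethyl-octahydro-2H-chromen-6-yl]-2-methylpropanoic acid, via seco aldehyde acid 16 (not isolated)
Conditions: NaIO4, THF–H2O, rt; then NaClO2, NaH2PO4, 2-methyl-2-butene, t-BuOH–H2O, 0 °C to rt
Reagents that add atoms: water O; sodium chlorite [Na+].[O-]Cl=O
Why: Malaprade-type periodate cleavage of the α-ketol breaks C2–C3 (ketone carbon to acid, carbinol carbon to aldehyde) and Pinnick oxidation takes the neopentyl aldehyde to the second acid, while the vinyl group, the tertiary allylic ether and all five stereocentres are unaffected.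

Stereocentres: C13 comes from 1 and its C–O bond is never broken. C5 is formed unselectively in step 5 and resolved as a diastereomer in step 8. C10, C9 and C8 are set in step 8. The ee of 17 equals that of 1.

**Compound list**
1 | (R)-(−)-linalool, (3R)-3,7-dimethylocta-1,6-dien-3-ol | C=C[C@](C)(O)CCC=C(C)C | starting material
2 | (2E,6R)-2,6-dimethylocta-2,7-diene-1,6-diol | C=C[C@](C)(O)CC/C=C(\C)CO | intermediate
3 | (2E,6R)-6-hydroxy-2,6-dimethylocta-2,7-dien-1-yl methanesulfonate | C=C[C@](C)(O)CC/C=C(\C)COS(C)(=O)=O | intermediate (not isolated)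
4 | (3R,6E)-8-chloro-3,7-dimethylocta-1,6-dien-3-ol | C=C[C@](C)(O)CC/C=C(\C)CCl | intermediate
5 | (3R,6E)-3,7-dimethyl-9-(phenylsulfanyl)nona-1,6-dien-3-ol | C=C[C@](C)(O)CC/C=C(\C)CCSc1ccccc1 | intermediate
6 | [(3E,7R)-7-hydroxy-3,7-dimethylnona-3,8-dien-1-yl](methyl)(phenyl)sulfonium iodide | C=C[C@](C)(O)CC/C=C(\C)CC[S+](C)c1ccccc1.[I-] | intermediate (not isolated)
7 | (3R,6E)-9-iodo-3,7-dimethylnona-1,6-dien-3-ol | C=C[C@](C)(O)CC/C=C(\C)CCI | intermediate
8 | 3-ethoxy-5,5-dimethylcyclohex-2-en-1-one | CCOC1=CC(=O)CC(C)(C)C1 | starting material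
9 | lithium 3-ethoxy-5,5-dimethylcyclohexa-1,3-dien-1-olate (kinetic enolate of 8) | CCOC1=CC([O-])=CC(C)(C)C1.[Li+] | intermediate (not isolated)
10 | 3-ethoxy-6-[(3E,7R)-7-hydroxy-3,7-dimethylnona-3,8-dien-1-yl]-5,5-dimethylcyclohex-2-en-1-one, 1:1 C6 epimers | CCOC1=CC(=O)C(CC/C(C)=C/CC[C@@](C)(O)C=C)C(C)(C)C1 | intermediate
11 | 3-ethoxy-6-[(3E,7R)-7-hydroxy-3,7-dimethylnona-3,8-dien-1-yl]-1,5,5-trimethylcyclohex-2-en-1-ol, epimer mixture | CCOC1=CC(C)(O)C(CC/C(C)=C/CC[C@@](C)(O)C=C)C(C)(C)C1 | intermediate (not isolated)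
12 | 4-[(3E,7R)-7-hydroxy-3,7-dimethylnona-3,8-dien-1-yl]-3,5,5-trimethylcyclohex-2-en-1-one, 1:1 C4 epimers | CC1=CC(=O)CC(C)(C)C1CC/C(C)=C/CC[C@@](C)(O)C=C | intermediate
13 | dipotassium salt of 12 (C6 enolate and side-chain alkoxide) | CC1=CC([O-])=CC(C)(C)C1CC/C(C)=C/CC[C@@](C)([O-])C=C.[K+].[K+] | intermediate (not isolated)
14 | 6-hydroxy-4-[(3E,7R)-7-hydroxy-3,7-dimethylnona-3,8-dien-1-yl]-3,5,5-trimethylcyclohex-2-en-1-one, epimers at C4 and C6 | CC1=CC(=O)C(O)C(C)(C)C1CC/C(C)=C/CC[C@@](C)(O)C=C | intermediate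
15 | (13R)-8α,13-epoxy-3ξ-hydroxy-5β-labd-14-en-2-one (5β-H, 9α-H, 10β-CH3, 8β-CH3; C3 epimers) | C=C[C@@]1(C)CC[C@@H]2[C@@]3(C)CC(=O)C(O)C(C)(C)[C@H]3CC[C@@]2(C)O1 | intermediate
16 | (13R)-8α,13-epoxy-3-oxo-2,3-seco-5β-labd-14-en-2-oic acid | C=C[C@@]1(C)CC[C@@H]2[C@@](C)(CC(=O)O)[C@@H](C(C)(C)C=O)CC[C@@]2(C)O1 | intermediate (not isolated)
17 | 2-[(2R,4aR,5S,6S,8aR)-5-(carboxymethyl)-2-ethenyl-2,5,8a-trimethyl-octahydro-2H-chromen-6-yl]-2-methylpropanoic acid, (13R)-8α,13-epoxy-2,3-seco-5β-labd-14-ene-2,3-dioic acid | C=C[C@@]1(C)CC[C@@H]2[C@@](C)(CC(=O)O)[C@@H](C(C)(C)C(=O)O)CC[C@@]2(C)O1 | target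

**Step count and risks**
Total steps: 9. Longest linear sequence: 9 steps (1 → 17); 8 enters at step 5.

Most likely to fail:

Step 8 (cascade). The β-carbon C10 is hindered by the methyl and the adjacent gem-dimethyl group. The C8 cation may lose a proton instead of being trapped. The C8 epimer (cis-fused ether) is the likeliest stereochemical by-product. The tertiary allylic alkoxide may ionise if the mixture is warmed.

Step 5 (alkylation). The enolate carbon lies next to a quaternary centre and the homoallylic iodide can undergo E2 elimination to a diene. The fallback sets out from 7 and comes back at 10. The far more nucleophilic dianion of commercial 5,5-dimethylcyclohexane-1,3-dione (LiN(i-Pr)2, 3.3 equiv, THF–DMPU) is alkylated at C4 with 7 to give 4-[(3E,7R)-7-hydroxy-3,7-dimethylnona-3,8-dien-1-yl]-5,5-dimethylcyclohexane-1,3-dione F1. O-ethylation (Et2SO4, K2CO3, acetone) at the less hindered oxygen, remote from the side chain, then gives 10.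

Step 9 (ring-A scission). Periodate cleavage of the hindered α-ketol may be slow and the aldehyde acid may be hard to oxidise cleanly. The fallback sets out from 15 and comes back at 17. Dess–Martin periodinane oxidises the ketol to the diosphenol (13R)-8α,13-epoxy-2-hydroxy-5β-labda-1,14-dien-3-one F2, and alkaline H2O2 (NaOH, aq. MeOH) cleaves its C2–C3 bond directly to the diacid 17.

**Further compounds**
F1 | step 5 | 4-[(3E,7R)-7-hydroxy-3,7-dimethylnona-3,8-dien-1-yl]-5,5-dimethylcyclohexane-1,3-dione (C4 epimers) | O=C1CC(=O)C(CC/C(C)=C/CC[C@@](C)(O)C=C)C(C)(C)C1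
F2 | step 9 | (13R)-8α,13-epoxy-2-hydroxy-5β-labda-1,14-dien-3-one | C=C[C@@]1(C)CC[C@@H]2[C@@]3(C)C=C(O)C(=O)C(C)(C)[C@H]3CC[C@@]2(C)O1
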